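**Retrosynthetic overview** (cembrane numbering: C1 = isopropyl-bearing alkene carbon, C4 = CO2Me-bearing carbon, C7 = CH–OAc, C8 = C(Me)–O, C12/C20 = lactone α-carbon/carbonyl; target is 7R,8S)
1. The 14-membered carbocycle is closed last at C14–C1 (alkyl–alkenyl) by an electrochemical Ni-catalysed decarboxylative alkenylation onto a (Z)-dienyl iodide.
2. The dienoate arm comes from an HWE olefination (C3=C4) with (Z)-3-iodo-4-methylpent-2-enal and a photochemical silyl-radical Giese addition (C5–C6) of a C6 bromide to trimethyl 2-phosphonoacrylate.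
3. The β-acetoxy bromide comes from a terminal acetonide; the seven-membered α,β-unsaturated ε-lactone comes from RCM of a tertiary 2-alkylacrylate.
4. C8 is set by chelation-controlled MeMgBr addition to a ketone made from methyl (R)-glycerate acetonide, which supplies C7.
5. Ring order: ε-lactone first (step 6), macrocycle second (step 14).

Assumption: 2-methyleneglutaric acid, 4-methylpent-2-yn-1-ol and trimethyl 2-phosphonoacrylate are treated as catalogue chemicals.

**Step 1**
Reactants: 1, methyl (4R)-2,2-dimethyl-1,3-dioxolane-4-carboxylate; 2, but-3-en-1-ylmagnesium bromide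
Product: 3, 1-[(4R)-2,2-dimethyl-1,3-dioxolan-4-yl]pent-4-en-1-one
Conditions: MeNHOMe·HCl, i-PrMgCl, THF, −20 °C; then 2, −20 → 0 °C (Weinreb amide not isolated)
Reagents that add atoms: but-3-en-1-ylmagnesium bromide (2), C=CCC[Mg]Br
Why: One-pot Weinreb ketone synthesis; the chelated tetrahedral adduct stops over-addition, and C7 (R) is carried unchanged from the glycerate.

**Step 2**
Reactants: 3
Product: 4, (2S)-2-[(4R)-2,2-dimethyl-1,3-dioxolan-4-yl]hex-5-en-2-ol
Conditions: MeMgBr, Et2O/CH2Cl2, −78 °C
Reagents that add atoms: methylmagnesium bromide, C[Mg]Br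
Why: Cram-chelate-controlled Grignard addition: Mg bridges the ketone and the α-dioxolane oxygen and methyl attacks from the H-face of C7, giving the 8S carbinol (oxygens anti along C6–C9; dr about 10:1 expected, minor isomer removed by chromatography).

**Step 3**
Reactants: 5, 2-methylidenepentanedioic acid (2-methyleneglutaric acid)
Product: 6, 3-methylideneoxane-2,6-dione (2-methyleneglutaric anhydride)
Conditions: Ac2O, 100 °C, then distil
Reagents that add atoms: none
Why: Cyclodehydration of a 1,5-diacid to the six-membered anhydride.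

**Step 4**
Reactants: 6
Product: 7, 2-methylidene-5-oxo-5-[2-(trimethylsilyl)ethoxy]pentanoic acid
Conditions: Me3SiCH2CH2OH, Et3N, DMAP (cat.), CH2Cl2, 0 °C → rt
Reagents that add atoms: 2-(trimethylsilyl)ethanol, C[Si](C)(C)CCO
Why: Regioselective anhydride alcoholysis at the more electrophilic non-conjugated carbonyl (as with itaconic anhydride) leaves the acrylic acid free and masks the future C14 carboxyl as a fluoride-labile TMSE ester.

**Step 5**
Reactants: 4; 7
Product: 8, 1-{(2S)-2-[(4R)-2,2-dimethyl-1,3-dioxolan-4-yl]hex-5-en-2-yl} 5-[2-(trimethylsilyl)ethyl] 2-methylidenepentanedioate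
Conditions: 7, (COCl)2, DMF (cat.), CH2Cl2, 0 °C → rt; then 4, LiHMDS, THF, −78 °C, add acid chloride, → 0 °C
Reagents that add atoms: none beyond reactant 7
Why: Acylation of a lithium tert-alkoxide with a methacryloyl-type acid chloride, the standard way to esterify hindered tertiary alcohols; no stereocentre is touched.

**Step 6**
Reactants: 8
Product: 9, 2-(trimethylsilyl)ethyl 3-{(7S)-7-[(4R)-2,2-dimethyl-1,3-dioxolan-4-yl]-7-methyl-2-oxo-2,5,6,7-tetrahydrooxepin-3-yl}propanoate
Conditions: Grubbs II (5 mol %), toluene (5 mM), 80 °C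
Reagents that add atoms: none
Why: Ring-closing metathesis of the terminal alkene with the 1,1-disubstituted acrylate (helped by the quaternary C8) forms the ε-lactone; the ring forces C20 cis to C10 at the new C11=C12 bond.

**Step 7**
Reactants: 9
Product: 10, 2-(trimethylsilyl)ethyl 3-{(7S)-7-[(1R)-1,2-dihydroxyethyl]-7-methyl-2-oxo-2,5,6,7-tetrahydrooxepin-3-yl}propanoate
Conditions: AcOH/H2O (4:1), 45 °C
Reagents that add atoms: none
Why: Mild acetal hydrolysis; the TMSE ester and the lactone survive, and translactonisation would need an 8- or 9-membered ring.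

**Step 8**
Reactants: 10
Product: 11, 2-(trimethylsilyl)ethyl 3-{(7S)-7-[(1S)-1-acetoxy-2-bromoethyl]-7-methyl-2-oxo-2,5,6,7-tetrahydrooxepin-3-yl}propanoate
Conditions: MeC(OMe)3, PPTS (cat.), CH2Cl2, rt; then AcBr, CH2Cl2, 0 °C
Reagents that add atoms: trimethyl orthoacetate, COC(C)(OC)OC (acetyl group); acetyl bromide, CC(=O)Br (bromine)
Why: Kolb–Sharpless one-pot diol → acetoxy bromide: the cyclic orthoacetate gives an acetoxonium ion that bromide opens at the primary carbon, so C7 keeps its configuration (the descriptor becomes S only because CH2Br outranks C8) and the C7 acetate of the target is installed.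

**Step 9**
Reactants: 11; 12, trimethyl 2-phosphonoacrylate (methyl 2-(dimethoxyphosphoryl)prop-2-enoate)
Product: 13, 2-(trimethylsilyl)ethyl 3-{(7S)-7-[(1R)-1-acetoxy-4-(dimethoxyphosphoryl)-5-methoxy-5-oxopentyl]-7-methyl-2-oxo-2,5,6,7-tetrahydrooxepin-3-yl}propanoate (mixture at the CH–P carbon)
Conditions: 12 (4 equiv), (TMS)3SiH, Ir[dF(CF3)ppy]2(dtbbpy)PF6 (1 mol %), Na2CO3, MeCN (0.2 M), 450 nm LEDs, rt
Reagents that add atoms: trimethyl 2-phosphonoacrylate (12), C=C(C(=O)OC)P(=O)(OC)OC
Why: Photochemical silyl-radical halogen-atom transfer followed by Giese addition forms C5–C6; the excess of the doubly activated acceptor at high concentration outruns 6-exo attack of the C6 radical on the lactone enoate and the slow 1,2-acetoxy shift.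

**Step 10**
Reactants: 14, 4-methylpent-2-yn-1-ol
Product: 15, (Z)-3-iodo-4-methylpent-2-en-1-ol
Conditions: Red-Al, THF, 0 °C → rt; then I2, −78 °C
Reagents that add atoms: iodine, II
Why: Hydroxyl-directed trans-hydroalumination and iodinolysis places iodine on C3 cis to CH2OH, which fixes the later C1=C2 geometry.

**Step 11**
Reactants: 15
Product: 16, (Z)-3-iodo-4-methylpent-2-enal
Conditions: MnO2, CH2Cl2, rt
Reagents that add atoms: none
Why: Chemoselective allylic alcohol oxidation that leaves the vinyl iodide and its geometry intact.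

**Step 12**
Reactants: 13; 16
Product: 17, methyl (2E,4Z)-2-{(3R)-3-acetoxy-3-[(2S)-2-methyl-7-oxo-6-(3-oxo-3-[2-(trimethylsilyl)ethoxy]propyl)-2,3,4,7-tetrahydrooxepin-2-yl]propyl}-5-iodo-6-methylhepta-2,4-dienoate
Conditions: NaHMDS (1.0 equiv), THF, −78 °C; then 16, −78 → 0 °C
Reagents that add atoms: none beyond reactant 16
Why: Horner–Wadsworth–Emmons olefination of the α-alkyl phosphonoacetate gives the tiglate-type E C3=C4 alkene (CO2Me trans to C2; minor Z isomer separable) while the iodide stays cis to C3.

**Step 13**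
Reactants: 17
Product: 18, 3-{(7S)-7-[(1R,4E,6Z)-1-acetoxy-7-iodo-4-(methoxycarbonyl)-8-methylnona-4,6-dien-1-yl]-7-methyl-2-oxo-2,5,6,7-tetrahydrooxepin-3-yl}propanoic acid
Conditions: TASF, DMF, 0 °C → rt
Reagents that add atoms: none
Why: Fluoride-induced fragmentation of the TMSE ester, orthogonal to the acetate, methyl ester, lactone and vinyl iodide.

**Step 14**
Reactants: 18
Product: 19, sarcrassin D
Conditions: NHPI, DIC, DMAP (cat.), CH2Cl2, rt (redox-active ester used crude); then NiCl2·6H2O/2,2′-bipyridine (30 mol %), AgNO3, LiCl, DMF, (+)Mg/(−)RVC, constant current, syringe-pump addition to 2 mM, rt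
Reagents that add atoms: none
Why: Proposed new method: intramolecular (macrocyclising) Ni-electrocatalytic decarboxylative alkenylation. Electrogenerated Ni(0)/bpy adds oxidatively to the dienyl iodide; reduction of the tethered N-acyloxyphthalimide releases CO2 and the primary C14 radical (it has no fast cyclisation or 1,5-H shift available); the alkenyl–Ni(II) on the same chain captures it under high dilution and high Ni loading, and reductive elimination from Ni(III) forms C14–C1 with retention of alkene geometry. The closest known reaction is the intermolecular Ni-electrocatalytic coupling of redox-active esters with alkenyl iodides on a silver-nanoparticle cathode; ring-closing precedent comes from Ni/Cr alkenyl-iodide and tin-hydride radical macrocyclisations.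

**Compound list**
1 | methyl (4R)-2,2-dimethyl-1,3-dioxolane-4-carboxylate | COC(=O)[C@H]1COC(C)(C)O1 | starting material
2 | but-3-en-1-ylmagnesium bromide | C=CCC[Mg]Br | starting material
3 | 1-[(4R)-2,2-dimethyl-1,3-dioxolan-4-yl]pent-4-en-1-one | C=CCCC(=O)[C@H]1COC(C)(C)O1 | intermediate
4 | (2S)-2-[(4R)-2,2-dimethyl-1,3-dioxolan-4-yl]hex-5-en-2-ol | C=CCC[C@](C)(O)[C@H]1COC(C)(C)O1 | intermediate
5 | 2-methylidenepentanedioic acid | C=C(CCC(=O)O)C(=O)O | starting material
6 | 3-methylideneoxane-2,6-dione | C=C1CCC(=O)OC1=O | intermediate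
7 | 2-methylidene-5-oxo-5-[2-(trimethylsilyl)ethoxy]pentanoic acid | C=C(CCC(=O)OCC[Si](C)(C)C)C(=O)O | intermediate
8 | tertiary acrylate ester of 4 with 7 | C=CCC[C@](C)(OC(=O)C(=C)CCC(=O)OCC[Si](C)(C)C)[C@H]1COC(C)(C)O1 | intermediate
9 | (7S)-ε-lactone with (4R)-dioxolane and TMSE propanoate arm | C[Si](C)(C)CCOC(=O)CCC1=CCC[C@](C)(OC1=O)[C@H]1COC(C)(C)O1 | intermediate
10 | (7S)-lactone (1R)-1,2-diol | C[Si](C)(C)CCOC(=O)CCC1=CCC[C@](C)(OC1=O)[C@H](O)CO | intermediate
11 | (7S)-lactone (1S)-1-acetoxy-2-bromoethyl compound | C[Si](C)(C)CCOC(=O)CCC1=CCC[C@](C)(OC1=O)[C@H](OC(C)=O)CBr | intermediate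
12 | trimethyl 2-phosphonoacrylate | C=C(C(=O)OC)P(=O)(OC)OC | starting material
13 | phosphonoacetate Giese adduct | C[Si](C)(C)CCOC(=O)CCC1=CCC[C@](C)(OC1=O)[C@H](OC(C)=O)CCC(C(=O)OC)P(=O)(OC)OC | intermediate
14 | 4-methylpent-2-yn-1-ol | CC(C)C#CCO | starting material
15 | (Z)-3-iodo-4-methylpent-2-en-1-ol | CC(C)/C(I)=C/CO | intermediate
16 | (Z)-3-iodo-4-methylpent-2-enal | CC(C)/C(I)=C/C=O | intermediate
17 | (2E,4Z)-iododienoate TMSE ester | C[Si](C)(C)CCOC(=O)CCC1=CCC[C@](C)(OC1=O)[C@H](OC(C)=O)CC/C(C(=O)OC)=C\C=C(\C(C)C)I | intermediate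
18 | seco acid | OC(=O)CCC1=CCC[C@](C)(OC1=O)[C@H](OC(C)=O)CC/C(C(=O)OC)=C\C=C(\C(C)C)I | intermediate
19 | sarcrassin D | COC(=O)/C1=C/C=C(/C(C)C)CCC2=CCC[C@](C)(OC2=O)[C@H](OC(C)=O)CC1 | target

**Totals**
Total steps: 14. Longest linear sequence: 10 (steps 1, 2, 5, 6, 7, 8, 9, 12, 13, 14).

**Steps most likely to fail, with fallbacks**
1. Step 14 (new macrocyclisation; risks are radical reduction or dimerisation and Z → E drift of the alkenyl–Ni species). Fallback with known chemistry: close the ring at C3=C4 instead. Open anhydride 6 with N-hydroxyphthalimide so lactone 9 carries the redox-active ester, couple it intermolecularly with the dimethyl acetal of 16 under the established Ni-electrocatalytic decarboxylative alkenylation, then run steps 7–9 and finish with an intramolecular Masamune–Roush HWE macrocyclisation (LiCl, DBU, MeCN, high dilution).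
2. Step 2 (diastereoselectivity of the chelation-controlled methyl addition). Fallback: reverse the order of the two nucleophiles and the control element. Make the methyl ketone from the same Weinreb amide, then add the butenyl group under non-chelating Felkin–Anh conditions (butenyl–Ti(OiPr)3 or butenyllithium/CeCl3), which leads to the same 7R,8S alcohol 4.
3. Step 6 (RCM to a trisubstituted seven-membered enoate). Fallback: form the lactone alkene by intramolecular HWE. Acylate 4 with the 2-(diethoxyphosphoryl) analogue of 7, ozonise the terminal alkene to the C11 aldehyde, and cyclise with LiCl/DBU; the ring again enforces the required cis geometry.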